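**Retrosynthetic overview**

1. Manassantin A is C2-symmetric. The axis runs through O1 and the midpoint of the C3–C4 bond of the tetrahydrofuran (ring atoms O1, C2–C5), so C3 and C4 are equivalent methyl-bearing carbons, each next to a benzylic ring carbon that can be traced back to a carbonyl carbon: C3–C4 is the Cα–Cα' bond of a (2R,3R)-2,3-dimethylsuccinyl unit.
2. Two-directional endgame: both aryl ether C–O bonds and both carbinol centres go back to a bis-phenol core and a lactate-derived (S)-α-tosyloxy ketone (SN2 with inversion, then catalyst-controlled ketone reduction).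
3. Two-directional core assembly: both aryl–C2/C5 bonds go back to a 3,4-trans-dimethyl-2,5-bis(phenylsulfonyl)tetrahydrofuran; the C3/C4 methyl groups steer both arylations to the 2,3-cis-3,4-trans-4,5-cis pattern.
4. Key disconnection: C3–C4, made by ring-closing oxidative coupling of the two enolates of a dipropanoate held on BINOL; the axis sets C3 and C4, and the tether is then removed by reduction.
5. Order of ring formation: temporary ten-membered dilactone (step 2, C–C bond), opened in step 3; tetrahydrofuran (step 4, C–O bonds, from the dialdehyde); no other ring is made.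

Key step: step 2

Assumption: the binaphthyl axis is taken to favour one trans-dilactone (both methyl groups pseudo-equatorial on the twisted ten-membered ring); whichever BINOL enantiomer furnishes the (3R,4R)-dilactone, as checked on diol 6 by polarimetry, is used in step 1.

**Route**

Step 1
Reactants: 1 1,1'-bi-2-naphthol (the enantiomer that delivers the drawn configuration in step 2); 2 propanoyl chloride
Product: 3 1,1'-binaphthalene-2,2'-diyl dipropanoate
Conditions: 2 (2.4 equiv), Et3N, 4-(dimethylamino)pyridine (cat.), CH2Cl2, 0 °C to rt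
Reagents that add atoms: none
Why: Nucleophilic acyl substitution (amine-catalysed O-acylation) of both naphthol hydroxyls should be fast and complete; the binaphthyl axis is configurationally stable under these conditions and no new stereocentre forms.

Step 2
Reactants: 3 1,1'-binaphthalene-2,2'-diyl dipropanoate
Product: 5 cyclic 1,1'-binaphthalene-2,2'-diyl (2R,3R)-2,3-dimethylbutanedioate, via dilithium bis-enolate 4 (not isolated)
Conditions: LiN(iPr)2 (2.2 equiv), THF, −78 °C, 0.01 M, inverse addition; then CuCl2 (2.4 equiv) in DMF, −78 to 0 °C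
Reagents that add atoms: none
Why: Double deprotonation gives the C2-symmetric dilithium bis-enolate, and each enolate is oxidised by one electron by divalent copper (through copper enolates and α-acyl radicals), so that the two α-carbons join by radical–radical coupling or by radical–enolate coupling followed by the second oxidation; this is the oxidative coupling of ester enolates to succinates, run intramolecularly inside a diol-diester template. The only ring closed is the temporary ten-membered dilactone, by Cα–Cα' bond formation between two trigonal carbons that both become ring stereocentres, and it is pre-organised because the 2,2'-oxygens of the binaphthyl hold the two enolates a few ångström apart. Both new stereocentres (the later C3 and C4 of the tetrahydrofuran) are controlled by the binaphthyl axis: only the like combination of enolate faces keeps the C2 axis and gives the trans-dimethyl isomer, and the fixed helical twist of the ring should let only one of the two trans isomers carry both methyl groups pseudo-equatorially, away from the naphthalene faces. The step needs ring closure over oligomerisation (secured by the rigid cisoid tether, high dilution and inverse addition), coupling over Claisen condensation or ketene loss (secured by complete bis-enolisation at −78 °C), and one trans isomer over the meso-type and the mismatched trans isomers (secured by the axis). The α-centres of the aryl ester product stay epimerisable, so a minor isomer could still be equilibrated with a weak base to the most stable diastereomer before the tether is removed.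

Step 3
Reactants: 5 cyclic 1,1'-binaphthalene-2,2'-diyl (2R,3R)-2,3-dimethylbutanedioate
Product: 6 (2R,3R)-2,3-dimethylbutane-1,4-diol
Conditions: LiAlH4, THF, 0 °C; then H2O
Reagents that add atoms: none
Why: Hydride reduction of the two aryl ester carbonyls (LiAlH4 ester reduction) should be faster than enolisation, so the tether leaves as recoverable BINOL and both methyl-bearing stereocentres pass unchanged into the C2-symmetric diol, on which sense and enantiopurity of the key step can be checked.

Step 4
Reactants: 6 (2R,3R)-2,3-dimethylbutane-1,4-diol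
Product: 8 (3R,4R)-3,4-dimethyl-2,5-bis(phenylsulfonyl)tetrahydrofuran, via (2R,3R)-2,3-dimethylbutanedial 7 (not isolated)
Conditions: (COCl)2, DMSO, CH2Cl2, −78 °C; iPr2NEt, −78 to −30 °C; cold pH 7 wash; then PhSO2H (2.5 equiv), CaCl2, CH2Cl2, rt
Reagents that add atoms: benzenesulfinic acid, O=S(O)c1ccccc1
Why: Swern oxidation activates both primary hydroxyls before any aldehyde is released, so the dialdehyde should form without lactol over-oxidation, and benzenesulfinic acid then traps it by hemiacetal cyclisation and twofold oxocarbenium capture (formation of a 2-sulfonyl cyclic ether), which closes the tetrahydrofuran by C–O bond formation with C3 and C4 untouched and the two anomeric centres as an inconsequential mixture.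

Step 5
Reactants: 8 (3R,4R)-3,4-dimethyl-2,5-bis(phenylsulfonyl)tetrahydrofuran; 9 1-(benzyloxy)-4-bromo-2-methoxybenzene
Product: 12 (2S,3R,4R,5S)-2,5-bis[4-(benzyloxy)-3-methoxyphenyl]-3,4-dimethyltetrahydrofuran, via arylmagnesium bromide 10 (not isolated), via arylzinc bromide 11 (not isolated)
Conditions: 9 (5 equiv), Mg, THF, rt; ZnBr2 (5 equiv), THF, 0 °C; then 8, THF, rt; aqueous NH4Cl
Reagents that add atoms: none
Why: Displacement of anomeric sulfones by an arylzinc reagent proceeds through five-membered oxocarbenium ions that are attacked on the inside face of the envelope with the neighbouring C-methyl pseudo-equatorial, so each aryl group should enter cis to the adjacent methyl and trans to the remote one (the two substituent effects reinforce each other), which sets C2 and C5 as S and gives the 2,3-cis-3,4-trans-4,5-cis core in one two-directional operation.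

Step 6
Reactants: 12 (2S,3R,4R,5S)-2,5-bis[4-(benzyloxy)-3-methoxyphenyl]-3,4-dimethyltetrahydrofuran
Product: 13 4,4'-[(2S,3R,4R,5S)-3,4-dimethyltetrahydrofuran-2,5-diyl]bis(2-methoxyphenol)
Conditions: H2 (1 atm), Pd/C (10% palladium on carbon), EtOAc–MeOH, rt
Reagents that add atoms: none
Why: Hydrogenolysis of the two aryl benzyl ethers should be much faster than cleavage of the ring benzylic C–O bonds, so the bis-phenol is released with all four ring stereocentres intact.

Step 7
Reactants: 14 ethyl (S)-lactate
Product: 15 (2S)-2-hydroxy-N-methoxy-N-methylpropanamide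
Conditions: MeNH(OMe)·HCl, iPrMgCl, THF, −20 to 0 °C
Reagents that add atoms: N,O-dimethylhydroxylamine hydrochloride, CNOC.Cl
Why: Aminolysis of the ester by the magnesium amide (Weinreb amide formation) occurs at low temperature with the hydroxyl carried as its magnesium alkoxide and should leave the lactate stereocentre untouched.

Step 8
Reactants: 15 (2S)-2-hydroxy-N-methoxy-N-methylpropanamide; 16 (3,4-dimethoxyphenyl)magnesium bromide
Product: 17 (2S)-1-(3,4-dimethoxyphenyl)-2-hydroxypropan-1-one
Conditions: iPrMgCl (1.0 equiv), THF, −20 °C; then 16 (1.5 equiv), 0 °C to rt; aqueous NH4Cl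
Reagents that add atoms: none
Why: Aryl Grignard addition to a Weinreb amide stops at the ketone stage through the chelated tetrahedral intermediate, and the preformed magnesium alkoxide protects the hydroxyl and disfavours enolisation, so the (S)-centre should be retained.

Step 9
Reactants: 17 (2S)-1-(3,4-dimethoxyphenyl)-2-hydroxypropan-1-one
Product: 18 (2S)-1-(3,4-dimethoxyphenyl)-1-oxopropan-2-yl 4-methylbenzenesulfonate
Conditions: TsCl, Et3N, 4-(dimethylamino)pyridine (cat.), CH2Cl2, 0 °C
Reagents that add atoms: 4-methylbenzenesulfonyl chloride, Cc1ccc(cc1)S(Cl)(=O)=O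
Why: O-Sulfonylation does not involve the C–O bond of the stereocentre, so the (S)-configuration is kept and the hydroxyl becomes a leaving group activated by the adjacent carbonyl.

Step 10
Reactants: 13 4,4'-[(2S,3R,4R,5S)-3,4-dimethyltetrahydrofuran-2,5-diyl]bis(2-methoxyphenol); 18 (2S)-1-(3,4-dimethoxyphenyl)-1-oxopropan-2-yl 4-methylbenzenesulfonate
Product: 19 (2R,2'R)-2,2'-{[(2S,3R,4R,5S)-3,4-dimethyltetrahydrofuran-2,5-diyl]bis[(2-methoxy-4,1-phenylene)oxy]}bis[1-(3,4-dimethoxyphenyl)propan-1-one]
Conditions: 18 (2.4 equiv), Cs2CO3, DMF, 0 °C to rt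
Reagents that add atoms: none
Why: Williamson-type SN2 displacement of the α-keto tosylate by each caesium phenoxide is accelerated by the neighbouring carbonyl and proceeds with inversion, so the two (S)-tosylates should become the two (R)-aryl ether stereocentres in one two-directional operation.

Step 11
Reactants: 19 (2R,2'R)-2,2'-{[(2S,3R,4R,5S)-3,4-dimethyltetrahydrofuran-2,5-diyl]bis[(2-methoxy-4,1-phenylene)oxy]}bis[1-(3,4-dimethoxyphenyl)propan-1-one]
Product: 20 manassantin A
Conditions: (3aR)-1-methyl-3,3-diphenyltetrahydro-1H,3H-pyrrolo[1,2-c][1,3,2]oxazaborole [(R)-methyl CBS oxazaborolidine] (0.4 equiv), BH3·SMe2, THF, −20 °C; then MeOH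
Reagents that add atoms: none
Why: Corey–Bakshi–Shibata reduction delivers hydride to the Si face of each aryl ketone under catalyst control (aryl as the large group), which coincides with the Felkin–Anh preference of the α-aryloxy ketone (aryloxy group anti to the incoming hydride), so both carbinol centres should form as R and give the two (1R,2R) side chains of the target.

**Compound list**

1 | 1,1'-bi-2-naphthol, BINOL (one enantiomer; the axis cannot be written in SMILES) | Oc1ccc2ccccc2c1-c1c(O)ccc2ccccc12 | starting material
2 | propanoyl chloride | CCC(Cl)=O | starting material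
3 | 1,1'-binaphthalene-2,2'-diyl dipropanoate | CCC(=O)Oc1ccc2ccccc2c1-c1c(OC(=O)CC)ccc2ccccc12 | intermediate
4 | dilithium bis-enolate of 3 (each methyl cis to the aryloxy oxygen) | C/C=C(/[O-])Oc1ccc2ccccc2c1-c1c(O/C([O-])=C\C)ccc2ccccc12.[Li+].[Li+] | intermediate (not isolated)
5 | cyclic 1,1'-binaphthalene-2,2'-diyl (2R,3R)-2,3-dimethylbutanedioate, ten-membered dilactone | C[C@H]1C(=O)Oc2ccc3ccccc3c2-c2c(OC(=O)[C@@H]1C)ccc3ccccc23 | intermediate
6 | (2R,3R)-2,3-dimethylbutane-1,4-diol | OC[C@H](C)[C@@H](C)CO | intermediate
7 | (2R,3R)-2,3-dimethylbutanedial | O=C[C@H](C)[C@@H](C)C=O | intermediate (not isolated)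
8 | (3R,4R)-3,4-dimethyl-2,5-bis(phenylsulfonyl)tetrahydrofuran (mixture at C2/C5) | O=S(=O)(c1ccccc1)C1OC(S(=O)(=O)c2ccccc2)[C@H](C)[C@H]1C | intermediate
9 | 1-(benzyloxy)-4-bromo-2-methoxybenzene | COc1cc(Br)ccc1OCc1ccccc1 | starting material
10 | [4-(benzyloxy)-3-methoxyphenyl]magnesium bromide | COc1cc([Mg]Br)ccc1OCc1ccccc1 | intermediate (not isolated)
11 | [4-(benzyloxy)-3-methoxyphenyl]zinc bromide | COc1cc([Zn]Br)ccc1OCc1ccccc1 | intermediate (not isolated)
12 | (2S,3R,4R,5S)-2,5-bis[4-(benzyloxy)-3-methoxyphenyl]-3,4-dimethyltetrahydrofuran | COc1cc(ccc1OCc1ccccc1)[C@H]1O[C@H](c2ccc(OCc3ccccc3)c(OC)c2)[C@H](C)[C@H]1C | intermediate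
13 | 4,4'-[(2S,3R,4R,5S)-3,4-dimethyltetrahydrofuran-2,5-diyl]bis(2-methoxyphenol) | COc1cc(ccc1O)[C@H]1O[C@H](c2ccc(O)c(OC)c2)[C@H](C)[C@H]1C | intermediate
14 | ethyl (S)-lactate | C[C@H](O)C(=O)OCC | starting material
15 | (2S)-2-hydroxy-N-methoxy-N-methylpropanamide | C[C@H](O)C(=O)N(C)OC | intermediate
16 | (3,4-dimethoxyphenyl)magnesium bromide (THF solution) | COc1ccc([Mg]Br)cc1OC | starting material
17 | (2S)-1-(3,4-dimethoxyphenyl)-2-hydroxypropan-1-one | C[C@H](O)C(=O)c1ccc(OC)c(OC)c1 | intermediate
18 | (2S)-1-(3,4-dimethoxyphenyl)-1-oxopropan-2-yl 4-methylbenzenesulfonate | C[C@H](OS(=O)(=O)c1ccc(C)cc1)C(=O)c1ccc(OC)c(OC)c1 | intermediate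
19 | (2R,2'R)-2,2'-{[(2S,3R,4R,5S)-3,4-dimethyltetrahydrofuran-2,5-diyl]bis[(2-methoxy-4,1-phenylene)oxy]}bis[1-(3,4-dimethoxyphenyl)propan-1-one] | COc1ccc(cc1OC)C(=O)[C@@H](C)Oc1ccc(cc1OC)[C@H]1O[C@H](c2ccc(O[C@H](C)C(=O)c3ccc(OC)c(OC)c3)c(OC)c2)[C@H](C)[C@H]1C | intermediate
20 | manassantin A | COc1ccc([C@@H](O)[C@@H](C)Oc2ccc([C@H]3O[C@H](c4ccc(O[C@H](C)[C@H](O)c5ccc(OC)c(OC)c5)c(OC)c4)[C@H](C)[C@H]3C)cc2OC)cc1OC | target

**Step count and risks**

Total steps: 11. Longest linear sequence: 8 (steps 1–6, 10, 11); the side-chain electrophile is made in 3 steps (7–9).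

Steps most likely to fail:

Step 2. What may go wrong is weak facial discrimination by the axis during the C–C coupling (meso-type or antipodal dimethylsuccinate), or intermolecular coupling and ketene loss from the aryl ester enolates. The fallback gives up the tether and uses auxiliary-controlled intermolecular oxidative homocoupling of an N-acyloxazolidinone enolate. Setting out from propanoyl chloride 2, N-acylation of lithiated (S)-4-benzyloxazolidin-2-one (n-BuLi, THF, −78 °C) should give (S)-4-benzyl-3-propanoyloxazolidin-2-one F1. Its lithium enolate (LiN(iPr)2, THF, −78 °C) is dimerised with TiCl4 to (2R,3R)-1,4-bis[(4S)-4-benzyl-2-oxooxazolidin-3-yl]-2,3-dimethylbutane-1,4-dione F2, each α-carbon bonding on the face away from the benzyl group as in Evans alkylation. LiBH4 (THF–MeOH, 0 °C) then removes the auxiliary and gives diol 6, where the route is rejoined.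

Step 5. What may go wrong is loss of the second sulfinate from the first oxocarbenium ion or its enol ether with aromatisation to a furan, or erosion of facial selectivity in the first of the two arylations, for which only the second has a direct mono-sulfone model. The fallback replaces the two-directional arylation by a sequential one with a single activated anomeric position at a time. Setting out from diol 6, Swern oxidation as in step 4 followed by MeOH, HC(OMe)3 and camphorsulfonic acid should give (3R,4R)-2,5-dimethoxy-3,4-dimethyltetrahydrofuran F3. One equivalent of PhSO2H with CaCl2 exchanges one methoxy group to give (3R,4R)-2-methoxy-3,4-dimethyl-5-(phenylsulfonyl)tetrahydrofuran F4. Arylzinc bromide 11, which displaces the sulfinate but should leave the methyl acetal, gives (2S,3R,4R)-2-[4-(benzyloxy)-3-methoxyphenyl]-5-methoxy-3,4-dimethyltetrahydrofuran F5. A second exchange with PhSO2H gives (2S,3R,4R)-2-[4-(benzyloxy)-3-methoxyphenyl]-3,4-dimethyl-5-(phenylsulfonyl)tetrahydrofuran F6, and a second addition of 11 gives 12, where the route is rejoined.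

Step 10. What may go wrong is base-mediated enolisation that racemises the α-tosyloxy ketone or epimerises the α-aryloxy ketone product, and incomplete second alkylation. The fallback forms the aryl ether bonds by Mitsunobu reaction on an ester and builds the ketones afterwards. Setting out from bis-phenol 13 and ethyl (S)-lactate 14, PPh3 and diisopropyl azodicarboxylate (THF, 0 °C to rt) should give, with inversion, diethyl (2R,2'R)-2,2'-{[(2S,3R,4R,5S)-3,4-dimethyltetrahydrofuran-2,5-diyl]bis[(2-methoxy-4,1-phenylene)oxy]}dipropanoate F7. MeNH(OMe)·HCl with iPrMgCl converts it into (2R,2'R)-2,2'-{[(2S,3R,4R,5S)-3,4-dimethyltetrahydrofuran-2,5-diyl]bis[(2-methoxy-4,1-phenylene)oxy]}bis(N-methoxy-N-methylpropanamide) F8. Addition of (3,4-dimethoxyphenyl)magnesium bromide 16 then gives bis-ketone 19, where the route is rejoined.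

**Further compounds**

F1 | step 2 | (S)-4-benzyl-3-propanoyloxazolidin-2-one | CCC(=O)N1[C@@H](Cc2ccccc2)COC1=O
F2 | step 2 | (2R,3R)-1,4-bis[(4S)-4-benzyl-2-oxooxazolidin-3-yl]-2,3-dimethylbutane-1,4-dione | O=C([C@H](C)[C@@H](C)C(=O)N1[C@@H](Cc2ccccc2)COC1=O)N1[C@@H](Cc2ccccc2)COC1=O
F3 | step 5 | (3R,4R)-2,5-dimethoxy-3,4-dimethyltetrahydrofuran (mixture at C2/C5) | COC1OC(OC)[C@H](C)[C@H]1C
F4 | step 5 | (3R,4R)-2-methoxy-3,4-dimethyl-5-(phenylsulfonyl)tetrahydrofuran (mixture at C2/C5) | COC1OC(S(=O)(=O)c2ccccc2)[C@H](C)[C@H]1C
F5 | step 5 | (2S,3R,4R)-2-[4-(benzyloxy)-3-methoxyphenyl]-5-methoxy-3,4-dimethyltetrahydrofuran (mixture at C5) | COc1cc(ccc1OCc1ccccc1)[C@H]1OC(OC)[C@H](C)[C@H]1C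
F6 | step 5 | (2S,3R,4R)-2-[4-(benzyloxy)-3-methoxyphenyl]-3,4-dimethyl-5-(phenylsulfonyl)tetrahydrofuran (mixture at C5) | COc1cc(ccc1OCc1ccccc1)[C@H]1OC(S(=O)(=O)c2ccccc2)[C@H](C)[C@H]1C
F7 | step 10 | diethyl (2R,2'R)-2,2'-{[(2S,3R,4R,5S)-3,4-dimethyltetrahydrofuran-2,5-diyl]bis[(2-methoxy-4,1-phenylene)oxy]}dipropanoate | CCOC(=O)[C@@H](C)Oc1ccc(cc1OC)[C@H]1O[C@H](c2ccc(O[C@H](C)C(=O)OCC)c(OC)c2)[C@H](C)[C@H]1C
F8 | step 10 | (2R,2'R)-2,2'-{[(2S,3R,4R,5S)-3,4-dimethyltetrahydrofuran-2,5-diyl]bis[(2-methoxy-4,1-phenylene)oxy]}bis(N-methoxy-N-methylpropanamide) | CON(C)C(=O)[C@@H](C)Oc1ccc(cc1OC)[C@H]1O[C@H](c2ccc(O[C@H](C)C(=O)N(C)OC)c(OC)c2)[C@H](C)[C@H]1C
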